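Count time in days and every amount as a fraction of its charge, and read Monday's flask, the very flask asked about, as it has been followed so far.

common to all: starting material 0.12 M; coupling partner 0.132 M; free catalyst 0.12 mM; impurity 20 µM
- Monday's: the very flask that is asked about, followed so far
- flask: 

Monday's run (percent of the starting material charged)

| time / d | product / % | starting material / % |
|---|---|---|
| 0.333 | 3 | 99 |
| 0.625 | 8 | 93 |
| 1.04 | 14 | 91 |
| 2.00 | 21 | 76 |
| 4.00 | 38 | 61 |

(each reading ± 2 percentage points)

- apparent order in free catalyst when 30 % of the starting material are converted (percent change of the rate of making product for one percent more free catalyst charged)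
- apparent order in coupling partner when 30 % of the starting material are converted (percent change of the rate of making product for one percent more coupling partner charged)

- what was read earlier has a scatter of 2 percentage points, one standard deviation
- no earlier run changes the charge of free catalyst; that part of a forecast is a guess
- no earlier run changes the charge of coupling partner; that part of a forecast is a guess

Draw the starting material first: 61 % left after 4.00 d gives a fractional loss of 0.124 d⁻¹, so start the curve at that slope, draw no knee, since the readings show none beyond their scatter, and pass 30 % conversion near 2.89 d, where the rate of making product comes to 0.0104 M d⁻¹. Let the product level out at the whole charge, because the coupling partner is charged above the starting material, which makes starting material the limiting reagent.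

Now follow one molecule of free catalyst and suppose, as my own reckoning, that each impurity molecule takes one catalyst for good, so that the charge of 0.12 mM loses 20 µM and 0.100 mM stays at work. One percent more catalyst charged then goes wholly into that working rest, so take the ratio of the charge to the charge minus the impurity, the catalyst leverage, which is 1.20, and commit to it as the order in free catalyst if the rate follows the working catalyst. No earlier run changes the coupling partner, so reckon no order for it.

The forecast gave 1 for the catalyst, lower than my reckoning, and 0.5 for the coupling partner, noting “Nothing varied the catalyst either”. The flask gives 1.2 and 0.55.

    coupling partner ⇌ dormant form (K = 0.629, k = 0.0191 h⁻¹)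
    catalyst intermediate C → by-product + catalyst intermediate D (k = 54.5 h⁻¹)
    free catalyst + impurity → spent catalyst (k = 3.83 × 10⁵ M⁻¹ h⁻¹)
    catalyst intermediate A → catalyst intermediate B (k = 3240 h⁻¹)
    starting material + free catalyst → catalyst intermediate A (k = 104 M⁻¹ h⁻¹)
    catalyst intermediate E → free catalyst + product (k = 82.0 h⁻¹)
    catalyst intermediate D ⇌ catalyst intermediate E (K = 74.5, k = 768 h⁻¹)
    coupling partner + catalyst intermediate B ⇌ catalyst intermediate C (K = 5.90 M⁻¹, k = 531 M⁻¹ h⁻¹)

Read the flask in two stretches: by 0.800 d the impurity stood at 0 % of its charge and spent catalyst at 16.7 % of the catalyst charged, against the 16.7 % reckoned from the leverage, and spent catalyst still stood at 16.7 % at 8.00 d. The catalytic round meanwhile turned on the remainder, making product at 0.0102 M d⁻¹ at 2.87 d, and at 80.0 d, with starting material at 0 %, free catalyst stood at 83.3 % of the catalyst charged.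

The numbers in the tables stem from a simulated flask for substances that don't exist; noise was put on by code.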